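**Numbering.** Compounds 1–17 are fixed by the steps below and used throughout. "Geranyl" stands for (2E)-3,7-dimethylocta-2,6-dien-1-yl.

## Analysis of the target

Target 17 is a flavanone: a chroman-4-one (rings A and C) with a 3',4'-dimethoxyphenyl ring B at C2. Ring B carries an (E)-geranyl chain at C2', wedged between the junction carbon C1' and the 3'-methoxy group. Ring A has a phloroglucinol pattern with a free 5-OH, hydrogen-bonded to the C4 carbonyl, and a 7-OMe. The only stereocentre is C2 (S); the only other stereo element is the E double bond C2''=C3'' of the side chain. C2 is benzylic and β to the ketone through O1, so base or strong acid can erase it by retro-oxa-Michael opening to the 2'-hydroxychalcone. The 1,5-diene of the geranyl chain rules out strong protic or Lewis acids (cation–olefin cyclisation), late electrophilic halogenation or oxidation, and unselective hydrogenation. The hard points are placing the geranyl group at the most crowded position of ring B, keeping one phenol free beside three methyl ethers, and setting a labile stereocentre next to a doubly ortho-substituted aryl group. The strategy rests on two facts: C4 is a one-carbon carbonyl bridge between C4a of ring A and the C3–C2 unit, and C4a is flanked by two oxygens (O1 on C8a, OH on C5), so with both as free hydroxyls ring A is symmetric about the C4a–C7 axis.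

## Retrosynthetic reasoning

**17 to 14 (O–Si, then C2–H and C3–H).** The stereocentre is removed first. Cleaving the silyl ether of 16 and taking H2 off C2–C3 leads to the planar chromenone 14, which cannot racemise or ring-open. The forward reaction must deliver hydride to one face of C2 only, leave the carbonyl and both geranyl alkenes alone, and work without base; a chiral copper hydride catalyst fits. The silyl group on O5 (14 from 13) is needed because the free chelated phenol would quench the hydride and, as a metal phenoxide conjugated to C4, switch off the enone.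

**13 to 9, 10 and 7 (C4a–C4, C4–C3, O1–C2).** All three bonds of ring C that reach ring A or C4 are cut at once. This splits the molecule into halves of similar size and takes C4 from carbon monoxide 10. Because 9 has two equivalent hydroxyl groups around the carbon that becomes C4a, no protecting group or regiocontrol is needed on ring A. The chalcone cut (C2–C3 aldol, O1–C2) would need a ring A acetophenone with differentiated oxygens. A cut at C2–C1' would need a very hindered aryl nucleophile. The forward reaction must insert 10 before the alkyne couples and must close the ring in the 6-endo sense.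

**7 to 6, then 6 to 1 and 2 (alkyne carbon; C2'–C1'').** The terminal alkyne is traced to the aldehyde 6 by a one-carbon homologation. The aryl–CH2 bond of 6 is then cut, because its ring carbon lies between the formyl carbon and the 3-methoxy group of 1, the site where two directing groups cooperate in metalation. Veratraldehyde 1 already holds every oxygen of ring B, so only the geranyl electrophile 2 has to be added.

**9 to 8 (C–I).** The iodine sits between the two hydroxyl groups of 8, the position favoured in iodination of resorcinol phenoxides, so one step from a commercial phenol suffices.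

## Alternatives that were turned down

**Alternative 1: ring contraction of a benzodioxine enol acetal.** 
- Disconnection: the C2–C3 bond. The precursor is the racemic 4-methylene-1,3-benzodioxine A2, reachable from a ring A hydroxy acid, aldehyde 6 and a carbonyl methylenation. 
- Forward key step: a chiral Lewis acid ionises C2–O3 of A2 to an aryl-stabilised oxocarbenium ion with a tethered enolate, whose carbon attacks C2 to give A1. 
- For: C2–C3 and the stereocentre form in one event; the racemic acetal centre is erased on ionisation, so the step is stereoconvergent; the flavanone oxidation level is reached directly. A1 is the same compound as 16, one deprotection from 17. On directness of the stereo-forming step this alternative is stronger. 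
- Against: the enantio-determining event is recombination of an ion pair, with the chiral acid on the enolate oxygen and far from the prochiral carbon. In this substrate the cationic carbon is bonded to C1', and the C2''=C3'' alkene on C2' can close a five-membered ring onto it, a cation–olefin cyclisation that competes intramolecularly with the enolate. The same acid can reopen A1 by retro-oxa-Michael reaction and threatens the aryl silyl ether. 
- Comparison: the step count after 6 is about the same as in the chosen route. The chosen route never forms a cation next to the geranyl chain and sets C2 by a ligand-controlled hydride transfer of a known type.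

**Alternative 2: ring B by cycloaddition and aromatisation.** 
- Disconnection: C2'–C3' and C1'–C6' of ring B. 
- Forward key step: 3-methoxyfuran A5 and the geranyl-substituted ynoate A4 undergo [4+2] cycloaddition; the oxygen-bridged adduct opens under mild Lewis acid to the phenol A3. 
- For: the order ester, geranyl, oxygen on ring B follows from the polarity match of the nucleophilic C2 of A5 with the β carbon of A4. No organolithium or directed metalation is involved. On regiochemical certainty of ring B it is stronger than step 1 of the chosen route. 
- Against: it solves only ring B. A3 still needs O-methylation and adjustment of the ester before it reaches the stage of 6 or 7, which the chosen route reaches from 1 in one or two steps. A4 has a CH2 that is both propargylic and allylic and is prone to isomerise. A5 is volatile and acid-sensitive. Furan cycloadditions with disubstituted alkynes are sluggish and reversible. The opening uses a Lewis acid beside the diene. Ring C and C2 would still need another key step. 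
- Comparison: the chosen strategy spends its key step on ring C and on joining the two halves, and buys the ring B pattern with 1.

**Alternative 3: aryne annulation with a chiral hydroxy ester.** 
- Disconnection: O1–C8a and C4–C4a. 
- Forward key step: fluoride releases the ring A aryne from the silyl triflate A7; the alkoxide of the (S)-β-hydroxy ester A8 adds to C8a, the aryne carbon remote from the methoxymethoxy group; the aryl anion at C4a attacks the ester carbonyl and closes ring C to A6. 
- For: the stereocentre is made early in A8 by dependable carbonyl chemistry and its C–O bond is never broken. The alkoxy group directs the aryne addition. Two bonds form without a transition metal. On certainty of the enantioselective step it is stronger than the chosen route. 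
- Against: the alkoxide of A8 is a benzylic β-alkoxy ester, so retro-aldol cleavage (which also racemises) and elimination to the cinnamate compete with a slow alkoxide-to-aryne addition. The aryne is a strong enophile and A8 has two trisubstituted alkenes with allylic hydrogens. A6 forms in basic fluoride, the conditions under which flavanones open to chalcones. Ring A needs two different oxygen groups and A7 takes several steps, against one step to 9. The final acetal removal needs acid beside the diene. 
- Comparison: longer, with more points of failure. The chosen route uses an unprotected symmetric ring A and keeps the stereocentre away from all basic bond-forming steps.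

Key step: step 4

Assumption: (S)-DTBM-SEGPHOS is taken as the ligand enantiomer whose copper hydride attacks the face of C2 that leads to (2S); if the sense is the reverse, the (R) ligand is used and nothing else changes.

## Route

Step 1
Reactants: 1 veratraldehyde; 2 geranyl bromide
Product: 6 2-[(2E)-3,7-dimethylocta-2,6-dien-1-yl]-3,4-dimethoxybenzaldehyde, via lithium aminoalkoxide 3 (not isolated), via C2-lithiated aminoalkoxide 4 (not isolated), via geranylated aminoalkoxide 5 (not isolated)
Conditions: Me2NCH2CH2NHMe, n-BuLi, THF, −20 °C, then 1; n-BuLi, −20 °C; CuBr·SMe2 (10 mol %), 2 (excess), −78 → 0 °C; cold dil. aq HCl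
Reagents that add atoms: N,N,N'-trimethylethylenediamine, CNCCN(C)C, and n-butyllithium, [Li]CCCC (their atoms stay only in the intermediates 3, 4 and 5)
Why: The aminoalkoxide 3 masks the aldehyde and, together with the 3-methoxy group, directs lithiation to C2 (directed ortho-metalation at the cooperative site) to give 4. Copper-catalysed allylic substitution on 2 should occur at the primary carbon rather than the disubstituted γ carbon, with the E geometry kept, and acid work-up of 5 releases the aldehyde.

Step 2
Reactants: 6 2-geranyl-3,4-dimethoxybenzaldehyde
Product: 7 1-ethynyl-2-[(2E)-3,7-dimethylocta-2,6-dien-1-yl]-3,4-dimethoxybenzene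
Conditions: MeC(O)C(N2)P(O)(OMe)2, K2CO3, MeOH, 0 °C → rt
Reagents that add atoms: dimethyl (1-diazo-2-oxopropyl)phosphonate, COP(=O)(OC)C(=[N+]=[N-])C(C)=O
Why: Ohira–Bestmann variant of the Seyferth–Gilbert homologation: the diazomethylphosphonate anion formed by methanolysis adds to the aldehyde, phosphate is eliminated, and loss of N2 with 1,2-hydrogen shift gives the terminal alkyne. The mild carbonate base should leave the benzylic, allylic CH2 and the diene untouched.

Step 3
Reactants: 8 5-methoxyresorcinol
Product: 9 2-iodo-5-methoxyresorcinol
Conditions: I2, NaHCO3, THF–H2O, 0 °C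
Reagents that add atoms: iodine, II
Why: Electrophilic aromatic iodination of the phenoxide; in aqueous hydrogencarbonate resorcinols are iodinated at the carbon between the two hydroxyl groups. One equivalent of iodine at 0 °C limits polyiodination.

Step 4
Reactants: 9 2-iodo-5-methoxyresorcinol; 7 1-ethynyl-2-geranyl-3,4-dimethoxybenzene; 10 carbon monoxide
Product: 13 2-{2-[(2E)-3,7-dimethylocta-2,6-dien-1-yl]-3,4-dimethoxyphenyl}-5-hydroxy-7-methoxy-4H-chromen-4-one, via hydroxyaryl ynone 11 (not isolated), via diethylamino enone 12 (not isolated)
Conditions: PdCl2(PPh3)2 (5 mol %), CO (20 bar), Et2NH, 120 °C, autoclave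
Reagents that add atoms: diethylamine, CCNCC (its atoms stay only in intermediate 12)
Why: The divalent palladium precatalyst is reduced in the amine to zerovalent palladium, which inserts into the C–I bond of 9; CO insertion gives the aroylpalladium iodide, the amine-deprotonated alkyne 7 replaces iodide, and reductive elimination forms C4a–C4 and C4–C3 in the ynone 11. Diethylamine then adds to the β carbon of 11 to give the enaminone 12, and one of the two ortho hydroxyl groups attacks that carbon (6-endo-trig addition–elimination, equal overall to a 6-endo-dig closure of 11), expels diethylamine and forms O1–C2 of ring C. The closest known reaction type is the palladium-catalysed carbonylative annulation of ortho-iodophenols with terminal arylalkynes to flavones in secondary amines. No stereocentre is formed. The step needs CO insertion to outrun direct alkyne coupling, which would end in a 2-arylbenzofuran; the CO pressure and the absence of a copper co-catalyst secure this. It needs 6-endo rather than 5-exo closure (flavone, not aurone), which the enaminone path secures because the amine marks the β carbon as the only electrophilic site. It needs no choice between the two hydroxyl groups, since the mirror plane through C2 and C5 of 9 makes them equivalent and the one not used becomes the chelated 5-OH. The trisubstituted, unactivated geranyl alkenes should stay out of the palladium chemistry.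

Step 5
Reactants: 13 5-hydroxyflavone from step 4
Product: 14 5-{[tert-butyl(dimethyl)silyl]oxy}-2-(2-geranyl-3,4-dimethoxyphenyl)-7-methoxy-4H-chromen-4-one
Conditions: TBSOTf, 2,6-lutidine, CH2Cl2, 0 °C
Reagents that add atoms: tert-butyldimethylsilyl trifluoromethanesulfonate, CC(C)(C)[Si](C)(C)OS(=O)(=O)C(F)(F)F
Why: O-silylation of a hydrogen-bonded phenol needs the reactive silyl triflate; the hindered pyridine base traps the triflic acid so that the diene is not protonated. The silyl ether removes the acidic OH that would consume the copper hydride and deactivate the enone as a phenoxide.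

Step 6
Reactants: 14 5-silyloxyflavone
Product: 16 (2S)-5-{[tert-butyl(dimethyl)silyl]oxy}-2-(2-geranyl-3,4-dimethoxyphenyl)-7-methoxy-2,3-dihydro-4H-chromen-4-one, via silyl enol ether 15 (not isolated)
Conditions: Cu(OAc)2·H2O (5 mol %), (S)-DTBM-SEGPHOS (5.5 mol %), (EtO)2MeSiH, toluene, 0 °C → rt; then AcOH, THF–H2O, 0 °C
Reagents that add atoms: diethoxy(methyl)silane, CCO[SiH](C)OCC (its silyl group stays only in intermediate 15)
Why: Asymmetric copper hydride conjugate reduction: the bisphosphine-bound monovalent copper hydride transfers hydride to C2 on the face left open by the ligand, which sets (2S), and the copper enolate is silylated by the silane to 15, which is not reduced further and is hydrolysed by dilute acetic acid. Unactivated trisubstituted alkenes do not insert into the copper hydride, and the 5-silyloxy group shields the carbonyl from 1,2-reduction.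

Step 7
Reactants: 16 (2S)-5-silyloxyflavanone
Product: 17 (2S)-2-{2-[(2E)-3,7-dimethylocta-2,6-dien-1-yl]-3,4-dimethoxyphenyl}-5-hydroxy-7-methoxy-2,3-dihydro-4H-chromen-4-one
Conditions: Bu4NF, AcOH (1:1), THF, 0 °C
Reagents that add atoms: none
Why: Fluoride cleavage of the aryl silyl ether; the acetic acid buffer protonates the phenoxide at once, so no enolate is present to open ring C by retro-oxa-Michael reaction and C2 should keep its configuration.

## Compound list

1 | veratraldehyde (3,4-dimethoxybenzaldehyde) | COc1ccc(C=O)cc1OC | starting material
2 | geranyl bromide ((2E)-1-bromo-3,7-dimethylocta-2,6-diene) | BrC/C=C(\C)CCC=C(C)C | starting material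
3 | lithium {[2-(dimethylamino)ethyl](methyl)amino}(3,4-dimethoxyphenyl)methanolate | COc1ccc(C(O[Li])N(C)CCN(C)C)cc1OC | intermediate
4 | 2-lithio derivative of 3 | COc1ccc(C(O[Li])N(C)CCN(C)C)c([Li])c1OC | intermediate
5 | lithium {[2-(dimethylamino)ethyl](methyl)amino}(2-geranyl-3,4-dimethoxyphenyl)methanolate | COc1ccc(C(O[Li])N(C)CCN(C)C)c(C/C=C(\C)CCC=C(C)C)c1OC | intermediate
6 | 2-[(2E)-3,7-dimethylocta-2,6-dien-1-yl]-3,4-dimethoxybenzaldehyde | COc1ccc(C=O)c(C/C=C(\C)CCC=C(C)C)c1OC | intermediate
7 | 1-ethynyl-2-[(2E)-3,7-dimethylocta-2,6-dien-1-yl]-3,4-dimethoxybenzene | COc1ccc(C#C)c(C/C=C(\C)CCC=C(C)C)c1OC | intermediate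
8 | 5-methoxyresorcinol (5-methoxybenzene-1,3-diol) | COc1cc(O)cc(O)c1 | starting material
9 | 2-iodo-5-methoxyresorcinol (2-iodo-5-methoxybenzene-1,3-diol) | COc1cc(O)c(I)c(O)c1 | intermediate
10 | carbon monoxide | [C-]#[O+] | starting material
11 | 1-(2,6-dihydroxy-4-methoxyphenyl)-3-(2-geranyl-3,4-dimethoxyphenyl)prop-2-yn-1-one | COc1cc(O)c(C(=O)C#Cc2ccc(OC)c(OC)c2C/C=C(\C)CCC=C(C)C)c(O)c1 | intermediate
12 | 3-(diethylamino)-1-(2,6-dihydroxy-4-methoxyphenyl)-3-(2-geranyl-3,4-dimethoxyphenyl)prop-2-en-1-one (enamine geometry immaterial, either isomer closes) | COc1cc(O)c(C(=O)C=C(N(CC)CC)c2ccc(OC)c(OC)c2C/C=C(\C)CCC=C(C)C)c(O)c1 | intermediate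
13 | 2-{2-[(2E)-3,7-dimethylocta-2,6-dien-1-yl]-3,4-dimethoxyphenyl}-5-hydroxy-7-methoxy-4H-chromen-4-one | COc1cc(O)c2c(c1)oc(-c1ccc(OC)c(OC)c1C/C=C(\C)CCC=C(C)C)cc2=O | intermediate
14 | 5-{[tert-butyl(dimethyl)silyl]oxy}-2-(2-geranyl-3,4-dimethoxyphenyl)-7-methoxy-4H-chromen-4-one | COc1cc(O[Si](C)(C)C(C)(C)C)c2c(c1)oc(-c1ccc(OC)c(OC)c1C/C=C(\C)CCC=C(C)C)cc2=O | intermediate
15 | (2S)-5-{[tert-butyl(dimethyl)silyl]oxy}-4-{[diethoxy(methyl)silyl]oxy}-2-(2-geranyl-3,4-dimethoxyphenyl)-7-methoxy-2H-chromene | COc1cc(O[Si](C)(C)C(C)(C)C)c2c(c1)O[C@H](c1ccc(OC)c(OC)c1C/C=C(\C)CCC=C(C)C)C=C2O[Si](C)(OCC)OCC | intermediate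
16 | (2S)-5-{[tert-butyl(dimethyl)silyl]oxy}-2-(2-geranyl-3,4-dimethoxyphenyl)-7-methoxy-2,3-dihydro-4H-chromen-4-one | COc1cc(O[Si](C)(C)C(C)(C)C)c2c(c1)O[C@H](c1ccc(OC)c(OC)c1C/C=C(\C)CCC=C(C)C)CC2=O | intermediate
17 | (2S)-2-{2-[(2E)-3,7-dimethylocta-2,6-dien-1-yl]-3,4-dimethoxyphenyl}-5-hydroxy-7-methoxy-2,3-dihydro-4H-chromen-4-one | COc1cc(O)c2c(c1)O[C@H](c1ccc(OC)c(OC)c1C/C=C(\C)CCC=C(C)C)CC2=O | target

## Step count and risk

Total step count: 7. Longest linear sequence: 6 (steps 1, 2, 4, 5, 6, 7); step 3 is a one-step branch that joins at step 4.

**Step 4 (key step).** 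
- What may go wrong: direct alkyne coupling before CO insertion, followed by cyclisation to a benzofuran; capture of the aroylpalladium by diethylamine; slow oxidative addition into the electron-rich, doubly ortho-substituted iodide with reductive loss of iodine; closure in the 5-exo sense. 
- Fallback: build the ynone without palladium, setting out from 7 and 8 and returning at 11. Compound 8 is protected (MOMCl, i-Pr2NEt) as 1-methoxy-3,5-bis(methoxymethoxy)benzene F1. Lithiation between the two acetal oxygens (n-BuLi, THF, 0 °C) and DMF give 4-methoxy-2,6-bis(methoxymethoxy)benzaldehyde F2. The lithium acetylide of 7 (n-BuLi, THF, −78 °C) adds to F2 to give 3-(2-geranyl-3,4-dimethoxyphenyl)-1-[4-methoxy-2,6-bis(methoxymethoxy)phenyl]prop-2-yn-1-ol F3. MnO2 in CH2Cl2 oxidises F3 to 3-(2-geranyl-3,4-dimethoxyphenyl)-1-[4-methoxy-2,6-bis(methoxymethoxy)phenyl]prop-2-yn-1-one F4. Brief treatment with catalytic HCl in MeOH at room temperature removes both acetals and returns 11, which diethylamine in ethanol closes through 12 to 13 as in step 4.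

**Step 6.** 
- What may go wrong: slow hydride transfer to a β carbon that is a vinylogous ester and carries a twisted, ortho-substituted aryl group; poor facial selectivity because the ortho geranyl chain crowds both faces; competing 1,2-reduction; loss of the aryl silyl ether. 
- Fallback: racemic reduction followed by kinetic resolution, setting out from 14 and returning at 16. LiBH(s-Bu)3 in THF at −78 °C gives racemic 5-{[tert-butyl(dimethyl)silyl]oxy}-2-(2-geranyl-3,4-dimethoxyphenyl)-7-methoxy-2,3-dihydro-4H-chromen-4-one F5. Asymmetric transfer hydrogenation with [Cp*RhCl(TsDPEN)] and HCO2H/Et3N, using the TsDPEN enantiomer for which the (2R) ketone is the fast-reacting one, converts that enantiomer into (2R,4R)-5-{[tert-butyl(dimethyl)silyl]oxy}-2-(2-geranyl-3,4-dimethoxyphenyl)-7-methoxychroman-4-ol F6. The unreacted ketone 16 is separated; at best half of the material is kept.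

**Step 3.** 
- What may go wrong: iodination at C4 or C6 (between OH and OMe) instead of C2, and di-iodination. The wrong isomer would carry through to a 7-hydroxy-5-methoxy flavone. 
- Fallback: fix the position by directed metalation, setting out from 8 and returning at 9. Compound 8 is converted into 1-methoxy-3,5-bis(methoxymethoxy)benzene F1 as above. n-BuLi in THF at 0 °C followed by I2 gives 2-iodo-5-methoxy-1,3-bis(methoxymethoxy)benzene F7. Mild acid (catalytic HCl, MeOH, room temperature) removes the acetals to give 9.

**Step 1.** 
- What may go wrong: incomplete lithiation; in the allylation, attack at the γ terminus, loss of alkene geometry, and consumption of 2 by residual butyllithium. 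
- Fallback: separate metalation from C–C coupling, setting out from 1 (through 4) and returning at 6. The aryllithium 4 is quenched with Me3SnCl; acid work-up gives 3,4-dimethoxy-2-(trimethylstannyl)benzaldehyde F8, which is purified and its substitution pattern checked. Stille allylation of F8 with 2 (Pd2(dba)3, AsPh3, DMF, 50 °C) proceeds through a π-allylpalladium intermediate that couples at its less hindered end and should give 6.

## Further compounds

F1 | step 4 | 1-methoxy-3,5-bis(methoxymethoxy)benzene | COCOc1cc(OC)cc(OCOC)c1
F2 | step 4 | 4-methoxy-2,6-bis(methoxymethoxy)benzaldehyde | COCOc1cc(OC)cc(OCOC)c1C=O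
F3 | step 4 | 3-(2-geranyl-3,4-dimethoxyphenyl)-1-[4-methoxy-2,6-bis(methoxymethoxy)phenyl]prop-2-yn-1-ol (racemic) | COCOc1cc(OC)cc(OCOC)c1C(O)C#Cc1ccc(OC)c(OC)c1C/C=C(\C)CCC=C(C)C
F4 | step 4 | 3-(2-geranyl-3,4-dimethoxyphenyl)-1-[4-methoxy-2,6-bis(methoxymethoxy)phenyl]prop-2-yn-1-one | COCOc1cc(OC)cc(OCOC)c1C(=O)C#Cc1ccc(OC)c(OC)c1C/C=C(\C)CCC=C(C)C
F5 | step 6 | racemic 5-{[tert-butyl(dimethyl)silyl]oxy}-2-(2-geranyl-3,4-dimethoxyphenyl)-7-methoxy-2,3-dihydro-4H-chromen-4-one | COc1cc(O[Si](C)(C)C(C)(C)C)c2c(c1)OC(c1ccc(OC)c(OC)c1C/C=C(\C)CCC=C(C)C)CC2=O
F6 | step 6 | (2R,4R)-5-{[tert-butyl(dimethyl)silyl]oxy}-2-(2-geranyl-3,4-dimethoxyphenyl)-7-methoxychroman-4-ol | COc1cc(O[Si](C)(C)C(C)(C)C)c2c(c1)O[C@@H](c1ccc(OC)c(OC)c1C/C=C(\C)CCC=C(C)C)C[C@H]2O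
F7 | step 3 | 2-iodo-5-methoxy-1,3-bis(methoxymethoxy)benzene | COCOc1cc(OC)cc(OCOC)c1I
F8 | step 1 | 3,4-dimethoxy-2-(trimethylstannyl)benzaldehyde | COc1ccc(C=O)c([Sn](C)(C)C)c1OC
A1 | alternative 1 | (2S)-5-{[tert-butyl(dimethyl)silyl]oxy}-2-(2-geranyl-3,4-dimethoxyphenyl)-7-methoxychroman-4-one | COc1cc(O[Si](C)(C)C(C)(C)C)c2c(c1)O[C@H](c1ccc(OC)c(OC)c1C/C=C(\C)CCC=C(C)C)CC2=O
A2 | alternative 1 | racemic 5-{[tert-butyl(dimethyl)silyl]oxy}-2-(2-geranyl-3,4-dimethoxyphenyl)-7-methoxy-4-methylidene-4H-1,3-benzodioxine | COc1cc(O[Si](C)(C)C(C)(C)C)c2c(c1)OC(c1ccc(OC)c(OC)c1C/C=C(\C)CCC=C(C)C)OC2=C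
A3 | alternative 2 | methyl 2-[(2E)-3,7-dimethylocta-2,6-dien-1-yl]-3-hydroxy-4-methoxybenzoate | COC(=O)c1ccc(OC)c(O)c1C/C=C(\C)CCC=C(C)C
A4 | alternative 2 | methyl (5E)-6,10-dimethylundeca-5,9-dien-2-ynoate | COC(=O)C#CC/C=C(\C)CCC=C(C)C
A5 | alternative 2 | 3-methoxyfuran | COc1ccoc1
A6 | alternative 3 | (2S)-2-(2-geranyl-3,4-dimethoxyphenyl)-7-methoxy-5-(methoxymethoxy)chroman-4-one | COc1cc(OCOC)c2c(c1)O[C@H](c1ccc(OC)c(OC)c1C/C=C(\C)CCC=C(C)C)CC2=O
A7 | alternative 3 | 5-methoxy-3-(methoxymethoxy)-2-(trimethylsilyl)phenyl trifluoromethanesulfonate | COCOc1cc(OC)cc(OS(=O)(=O)C(F)(F)F)c1[Si](C)(C)C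
A8 | alternative 3 | methyl (3S)-3-(2-geranyl-3,4-dimethoxyphenyl)-3-hydroxypropanoate | COC(=O)C[C@H](O)c1ccc(OC)c(OC)c1C/C=C(\C)CCC=C(C)C
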